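**Remarks on assumptions**

- Atom labels: C7–C9 are the benzylic carbon, the bridgehead carbon and the OCH2 carbon of the guaiacyl half. C7'–C9' are the same positions of the central half. C7''–C9'' are the carbons of the side chain.
- The sense of induction of the aminoindanol-derived triazolium catalyst with this pair of aldehydes cannot be predicted with certainty. The route is written for the catalyst enantiomer that delivers the (4S,5S) lactone 6; both enantiomers of the catalyst are accessible.
- Allyloxy-tert-butyldimethylsilane (1) and (S)-4-benzyl-3-(chloroacetyl)oxazolidin-2-one (21) are taken as commercially available.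

## Analysis of the target

The compound is a sesquilignan built on a cis-fused 3,7-dioxabicyclo[3.3.0]octane (furofuran), in which ring A (C7, O, C9', C8', C8) carries the 4-hydroxy-3-methoxyphenyl (guaiacyl) group on C7 and ring B (C7', O, C9, C8, C8') carries the central 3,5-dimethoxyphenyl ring on C7'. The 4-oxygen of that central ring is bonded to C8'' of a 1-(4-hydroxy-3,5-dimethoxyphenyl)propane-1,3-diol side chain. The core stereocentres are 7R, 8S, 7'S and 8'S: the bridgehead hydrogens are cis, the guaiacyl ring lies on the convex face (trans to C9) and the central ring on the concave face (cis to C9'), so the two halves differ in aryl group and in configuration. The side chain adds 7''R and 8''R, the threo (syn) pair, which is too far from the core for substrate control. Sensitive features are the two free phenols, the para-hydroxybenzylic alcohol at C7'' (quinone methide formation, oxidation) and the benzylic ether bonds C7–O and C7'–O, which are open to hydrogenolysis and to acid. Ionisation at C7' would scramble the concave aryl group with the convex one, and since the two arrangements are expected to be close in energy, nothing would restore it. The difficulties are therefore an unsymmetrical furofuran that cannot come from a dimerisation, a kinetically set concave aryl group that must survive every later step, a side chain needing reagent control, and three phenols to be unmasked in the right order. The route rests on one observation: in ring B the aryl group on C7' and the CH2O carbon C9' on C8' are cis, and O–C7'–C8'–C8–C9 is the skeleton of a γ-aryl-γ-butyrolactone once C9 is a carbonyl carbon.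

## Retrosynthetic reasoning

**Side chain (26 ⇒ 25 ⇒ 24 ⇒ 22 + 23; 22 ⇒ 20 + 21).** The last two operations only remove silyl groups (25) and the chiral auxiliary (24). The real cut is C7''–C8'' in 24. Cutting the O–C8'' bond instead would require a hindered 2,6-dimethoxyphenol to displace a leaving group on a secondary carbon flanked by two oxygenated carbons. With the C–C cut, the aryl ether is made by alkylating phenol 20 at a primary carbon of 21, and both side-chain centres are set in one auxiliary-controlled syn aldol of 22 with 23. The syn aldol relation is the threo relation of the target.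

**Order of the phenols (20 ⇒ 19 ⇒ 18).** The central phenol must be free for the alkylation while the guaiacyl phenol is masked, so 20 comes from 19 by hydrogenolysis of the benzyl ether and 19 from 18 by silylation. The benzyl ether has to be in place up to 18 because the ring A closure needs the central ring to be non-phenolic.

**Ring A (18 ⇒ 16 through 17).** The O–C7 bond is cut. C7 is para to the only free phenol of 16, so oxidation gives the quinone methide 17 at this carbon alone and the C9' hydroxyl adds to it. Ring B already fixes C8 and C8' cis, so only a cis-fused bicycle can form, and the guaiacyl ring avoids the concave face that the central ring occupies.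

**Oxidation level of C9 (16 ⇒ 15 ⇒ 14 ⇒ 13 ⇒ 12).** The ether CH2 of ring B is traced back to the lactone carbonyl of 12 through diol 13 and primary tosylate 14. This way ring B is re-closed by attack of the C7' oxygen on C9, and the C7'–O bond, and with it the concave aryl group, is never broken.

**C8 and the C7–C8 bond (12 ⇒ 11 ⇒ 10 ⇒ 9 ⇒ 6 + 8).** The all-cis lactone 12 is the hydrogenation product of arylidene lactone 11, which comes from aldol adduct 9 through mesylate 10. The bond cut is C8–C7, between the α-carbon of lactone 6 and aldehyde 8. Direct alkylation of the enolate of 6 would place the benzyl group trans to C9'. Hydrogenation of the alkene from the open face places it cis, as ring A requires.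

**Lactone 6 (⇒ 3 + 5).** The bonds C8'–C7' and O–C9 are cut together. Enal 3 supplies C9, C8, C8' and C9' in the right oxidation states, and aldehyde 5 supplies C7' with the central ring. The forward reaction must join them with the cis relation and in the (4S,5S) sense.

**Building blocks.** Enal 3 comes from 1 and 2 by cross-metathesis, 5 and 23 from syringaldehyde 4, and 8 from vanillin 7, each in one step.

## Alternatives that were turned down

**Alternative 1:** The bonds C7'–C8' and C8–C7 would be cut on either side of a butenolide. In the forward sense the lithium anion of 2-[4-(benzyloxy)-3,5-dimethoxyphenyl]-1,3-dithiane A3 adds to the β-carbon of (5S)-5-(menthyloxy)furan-2(5H)-one A2 anti to the acetal substituent. The enolate is then trapped by aldehyde 8 to give the trans-disubstituted lactone A1.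
- For it: two C–C bonds and the configurations of C8 and C8' are set in one flask by the proven chiral-pool butenolide A2. The trans lactone maps correctly onto the cis ring fusion, and the concave aryl group could later be installed by hydride delivery to a C7' oxocarbenium ion from the convex face. On certainty of absolute configuration it is stronger than the chosen route.
- Against it: C7' arrives from dithiane A3 without configuration and C7 as an uncontrolled carbinol. The acetal carbon C9' and the lactone carbon C9 both need reduction, the dithiane must be hydrolysed next to electron-rich arenes, and the ring closures run under Lewis acid with both benzylic centres exposed. The menthyl auxiliary of A2 is stoichiometric.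
- In its place the chosen route sets C7' and C8' together, catalytically and already in their final relation, and needs no sulfur chemistry and fewer redox corrections.

**Alternative 2:** The bonds C9–C8 and O–C7 would be cut, so that both rings close in one step from the acyclic methoxymethyl ether A5. Me3SiOTf would ionise the acetal, the oxocarbenium carbon would be attacked by C8 of the styrene, and the benzylic cation at C7 would be captured by the silyl ether oxygen on C9'. The product A4 is the same substance as compound 19.
- For it: this is the shortest path to that late intermediate and clearly better in step economy.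
- Against it: the C7'/C8' pair must still be set beforehand in an acyclic precursor. An oxocarbenium ion on a benzylic homoallylic oxygen can undergo a 2-oxonia-Cope shift that breaks the C7'–C8' bond, and the electron-rich aryl group on C7' favours exactly this. A silyl triflate can also ionise the C7'–O bond, and the concave aryl group has no thermodynamic protection.
- In its place the chosen route never exposes C7' to a strong Lewis acid after it is set, and each ring closure has its own predictable stereocontrol.

**Alternative 3:** The O–C9 bond of ring B would be cut by a ring expansion. MgI2 would open the aroylcyclopropane lactone A7 at its CH2 carbon, and the enolate oxygen would displace iodide to give the bicyclic enol ether lactone A6.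
- For it: the step is stereospecific at C8, and a later hydrogenation of the C7'=C8' bond from the convex face would give the concave aryl group and the cis fusion in one event, which is at least as good a way to that feature as the chosen one.
- Against it: the double bond of A6 is tetrasubstituted and of push-pull type, hence hard to reduce. A7 requires diazo chemistry and an enantioselective cyclopropanation that sets three centres. The lactone at C9' still has to become an ether, and MgI2 may ionise the benzylic C7–O bond.
- In its place the chosen route reaches its key step in two steps from commercial materials and reduces a simple trisubstituted alkene.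

Key step: step 3

## Route

Step 1
Reactants: 1 allyloxy-tert-butyldimethylsilane; 2 (E)-but-2-enal (crotonaldehyde)
Product: 3 (E)-4-(tert-butyldimethylsilyloxy)but-2-enal
Conditions: second-generation Hoveyda–Grubbs catalyst (2.5 mol %), 2 (4 equiv), CH2Cl2, 40 °C
Reagents that add atoms: none
Why: Olefin cross-metathesis of a terminal allyl ether with an enal; the electron-poor partner hardly homodimerises, propene is lost, and the thermodynamically favoured (E)-enal should result.

Step 2
Reactants: 4 syringaldehyde
Product: 5 4-(benzyloxy)-3,5-dimethoxybenzaldehyde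
Conditions: BnBr, K2CO3, DMF, rt
Reagents that add atoms: benzyl bromide, BrCc1ccccc1
Why: Williamson ether synthesis on the phenoxide of 4; the aldehyde has no α-hydrogen and is inert to carbonate.

Step 3
Reactants: 3 (E)-4-(tert-butyldimethylsilyloxy)but-2-enal; 5 4-(benzyloxy)-3,5-dimethoxybenzaldehyde
Product: 6 (4S,5S)-5-[4-(benzyloxy)-3,5-dimethoxyphenyl]-4-{[(tert-butyldimethylsilyl)oxy]methyl}dihydrofuran-2(3H)-one (4,5-cis)
Conditions: chiral aminoindanol-derived N-mesityl triazolium chloride (15 mol %), DBU (15 mol %), THF, rt, slow addition of 3 to 5 (2 equiv)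
Reagents that add atoms: none
Why: The free carbene adds to the carbonyl carbon of 3 and proton transfer gives the extended Breslow intermediate, a homoenolate that is nucleophilic at C8'. C8' attacks the carbonyl carbon of the non-enolisable aldehyde 5 (bond C8'–C7'), the enol tautomerises to the acyl azolium, and the C7' alkoxide acylates at C9, closing the lactone by a 5-exo-trig addition–elimination (bond O–C9) and releasing the carbene. The closest known reaction type is the carbene-catalysed homoenolate annulation of enals with aromatic aldehydes, which gives cis-γ-butyrolactones. C8' and C7' are created in the same C–C bond-forming event: the cis relation follows from the compact transition state in which the aldehyde oxygen faces the enol and its aryl group points away from the catalyst, and the absolute sense from the indane-fused backbone, which blocks one face of the planar homoenolate. Three selectivities are needed. Cross-annulation in preference to self-annulation of the enal is secured by adding 3 slowly to an excess of 5, which cannot form a homoenolate itself. Addition must outrun loss of silanolate from C9', which the poor leaving-group ability of a silyloxide and the weak base favour. Cis and facial selectivity rest on the catalyst.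

Step 4
Reactants: 7 vanillin
Product: 8 3-methoxy-4-(triisopropylsilyloxy)benzaldehyde
Conditions: TIPSCl, imidazole, DMF, rt
Reagents that add atoms: triisopropylsilyl chloride, CC(C)[Si](Cl)(C(C)C)C(C)C
Why: Imidazole-promoted silylation of a phenol; the bulky silyl ether is chosen because it must survive a lithium enolate, an amidine base and hydride reagents.

Step 5
Reactants: 6 cis-lactone; 8 3-methoxy-4-(triisopropylsilyloxy)benzaldehyde
Product: 9 (3S,4S,5S)-5-[4-(benzyloxy)-3,5-dimethoxyphenyl]-4-{[(tert-butyldimethylsilyl)oxy]methyl}-3-{hydroxy[3-methoxy-4-(triisopropylsilyloxy)phenyl]methyl}dihydrofuran-2(3H)-one (3,4-trans, 4,5-cis; both carbinol epimers)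
Conditions: LiN(i-Pr)2, THF, −78 °C; 8; AcOH, −78 °C
Reagents that add atoms: none
Why: Aldol addition of the lithium enolate of the lactone to a non-enolisable aldehyde; the enolate reacts on the face away from the neighbouring CH2OSi group, and the configuration of the carbinol carbon does not matter because it is removed in step 6.

Step 6
Reactants: 9 aldol adduct
Product: 11 (3E,4S,5S)-5-[4-(benzyloxy)-3,5-dimethoxyphenyl]-4-{[(tert-butyldimethylsilyl)oxy]methyl}-3-[3-methoxy-4-(triisopropylsilyloxy)benzylidene]dihydrofuran-2(3H)-one, via C7 mesylate 10 (not isolated)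
Conditions: MsCl, Et3N, CH2Cl2, 0 °C; then DBU, rt
Reagents that add atoms: none
Why: Sulfonylation followed by base-induced E1cB elimination of the β-mesyloxy lactone; the (E)-arylidene lactone with the aryl group anti to the carbonyl is the usual thermodynamic product, and C4 and C5 are not touched.

Step 7
Reactants: 11 arylidene lactone
Product: 12 (3S,4S,5S)-5-[4-(benzyloxy)-3,5-dimethoxyphenyl]-4-{[(tert-butyldimethylsilyl)oxy]methyl}-3-[3-methoxy-4-(triisopropylsilyloxy)benzyl]dihydrofuran-2(3H)-one (all-cis)
Conditions: H2 (1 atm), 10 % Pd/C, Ph2S (cat.), EtOAc, rt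
Reagents that add atoms: none
Why: Heterogeneous hydrogenation of the exocyclic alkene; both existing substituents lie on one face of the lactone, so hydrogen should arrive from the other face, which places the new benzyl group cis to them and sets C8 (3S). Ph2S moderates the palladium so that the aryl benzyl ether and the benzylic lactone C–O bond are expected to be kept.

Step 8
Reactants: 12 all-cis lactone
Product: 13 (1S,2S,3S)-1-[4-(benzyloxy)-3,5-dimethoxyphenyl]-2-{[(tert-butyldimethylsilyl)oxy]methyl}-3-[3-methoxy-4-(triisopropylsilyloxy)benzyl]butane-1,4-diol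
Conditions: LiBH4, THF, 0 °C → rt
Reagents that add atoms: none
Why: Hydride reduction of a γ-lactone to the 1,4-diol; LiBH4 leaves aryl and alkyl silyl ethers alone, and no stereocentre is involved.

Step 9
Reactants: 13 diol
Product: 15 (2S,3S,4S)-2-[4-(benzyloxy)-3,5-dimethoxyphenyl]-3-{[(tert-butyldimethylsilyl)oxy]methyl}-4-[3-methoxy-4-(triisopropylsilyloxy)benzyl]tetrahydrofuran (all-cis), via primary tosylate 14 (not isolated)
Conditions: TsCl (1.1 equiv), pyridine, DMAP (cat.), 0 °C → rt, then 60 °C
Reagents that add atoms: none
Why: Selective sulfonylation of the primary hydroxyl followed by intramolecular Williamson etherification (5-exo-tet) by the benzylic hydroxyl; the C7'–O bond is never broken, so the cis configuration of the benzylic carbon is carried over, which a dehydration through a benzylic cation could not guarantee.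

Step 10
Reactants: 15 bis-silyl ether
Product: 16 [(2S,3S,4S)-2-[4-(benzyloxy)-3,5-dimethoxyphenyl]-4-(4-hydroxy-3-methoxybenzyl)tetrahydrofuran-3-yl]methanol
Conditions: TBAF (2.5 equiv), THF, 0 °C → rt
Reagents that add atoms: none
Why: Fluoride cleavage of both silyl ethers, driven by Si–F bond formation; the benzyl ether on the central ring is inert and keeps that ring out of the following oxidation.

Step 11
Reactants: 16 phenol alcohol
Product: 18 4-[(1R,3aS,4S,6aS)-4-[4-(benzyloxy)-3,5-dimethoxyphenyl]tetrahydro-1H,3H-furo[3,4-c]furan-1-yl]-2-methoxyphenol, via para-quinone methide 17 (not isolated)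
Conditions: DDQ (1.0 equiv), CH2Cl2, 0 °C
Reagents that add atoms: none
Why: DDQ dehydrogenation of a para-alkylphenol to a para-quinone methide, followed by intramolecular 1,6-addition of the primary hydroxyl (5-exo-trig), a known way to benzylic ethers in lignan chemistry. Ring B enforces the cis ring fusion; C7 (1R) should form with the guaiacyl ring on the convex face, because the transition state with the C8–H bond eclipsing the exocyclic C=C (least allylic 1,3-strain) leads there and the alternative would crowd two aryl groups on the concave face. One equivalent of oxidant at low temperature limits further oxidation.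

Step 12
Reactants: 18 furofuran phenol
Product: 19 triisopropylsilyl ether of 18: {4-[(1R,3aS,4S,6aS)-4-[4-(benzyloxy)-3,5-dimethoxyphenyl]tetrahydro-1H,3H-furo[3,4-c]furan-1-yl]-2-methoxyphenoxy}triisopropylsilane
Conditions: TIPSCl, imidazole, DMF, rt
Reagents that add atoms: triisopropylsilyl chloride, CC(C)[Si](Cl)(C(C)C)C(C)C
Why: Silylation of the only hydroxyl group; the guaiacyl phenol must be masked before the central phenol is freed and alkylated.

Step 13
Reactants: 19 benzyl ether
Product: 20 2,6-dimethoxy-4-[(1S,3aS,4R,6aS)-4-[3-methoxy-4-(triisopropylsilyloxy)phenyl]tetrahydro-1H,3H-furo[3,4-c]furan-1-yl]phenol (same core configuration as 19)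
Conditions: H2 (1 atm), 10 % Pd/C, EtOAc, rt, stopped at full conversion of 19
Reagents that add atoms: none
Why: Hydrogenolysis of an aryl benzyl ether, which under neutral conditions at atmospheric pressure is cleaved much faster than the dialkyl benzylic ether bonds of the furofuran.

Step 14
Reactants: 20 central phenol; 21 (S)-4-benzyl-3-(chloroacetyl)oxazolidin-2-one
Product: 22 (4S)-4-benzyl-3-[(aryloxy)acetyl]oxazolidin-2-one in which aryl is the 2,6-dimethoxy-4-(furofuranyl)phenyl group of 20
Conditions: K2CO3, DMF, rt
Reagents that add atoms: none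
Why: SN2 alkylation of a phenoxide by an α-chloro imide (Williamson); the carbon attacked is primary and activated by the carbonyl, so the hindered 2,6-dimethoxyphenoxide should still react readily, and the auxiliary stereocentre is not involved.

Step 15
Reactants: 4 syringaldehyde
Product: 23 4-(tert-butyldimethylsilyloxy)-3,5-dimethoxybenzaldehyde
Conditions: TBSCl, imidazole, DMF, rt
Reagents that add atoms: tert-butyldimethylsilyl chloride, CC(C)(C)[Si](C)(C)Cl
Why: Imidazole-promoted silylation of the phenol, which gives an aldol acceptor whose protecting group leaves in the final fluoride step.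

Step 16
Reactants: 22 aryloxyacetyl imide; 23 4-(tert-butyldimethylsilyloxy)-3,5-dimethoxybenzaldehyde
Product: 24 (4S)-4-benzyl-3-[(2S,3R)-2-(aryloxy)-3-[4-(tert-butyldimethylsilyloxy)-3,5-dimethoxyphenyl]-3-hydroxypropanoyl]oxazolidin-2-one (syn aldol; aryl as in 22)
Conditions: Bu2BOTf, i-Pr2NEt, CH2Cl2, −78 → 0 °C; 23, −78 → 0 °C; pH 7 buffer, MeOH, H2O2, 0 °C
Reagents that add atoms: none
Why: Evans syn aldol: the (Z)-boron enolate of the glycolate imide reacts through a chair Zimmerman–Traxler transition state in which the oxazolidinone carbonyl is turned away from the enolate oxygen and the benzyl group shields one face. The (S)-auxiliary thereby sets C8'' (2S in the imide) and C7'' (3R) with the syn relation that corresponds to the threo diol.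

Step 17
Reactants: 24 aldol adduct
Product: 25 (1R,2R)-2-(aryloxy)-1-[4-(tert-butyldimethylsilyloxy)-3,5-dimethoxyphenyl]propane-1,3-diol (aryl as in 22)
Conditions: LiBH4, THF, MeOH (1 equiv), 0 °C
Reagents that add atoms: none
Why: Reductive cleavage of the N-acyl oxazolidinone by hydride attack at the exocyclic carbonyl; the conditions are not basic enough to epimerise C8'', the auxiliary is released intact, and the descriptor of C8'' changes to R only because the priorities change.

Step 18
Reactants: 25 bis-silyl ether
Product: 26 target, 4-[(1R,3aS,4S,6aS)-4-(4-{[(1R,2R)-1,3-dihydroxy-1-(4-hydroxy-3,5-dimethoxyphenyl)propan-2-yl]oxy}-3,5-dimethoxyphenyl)tetrahydro-1H,3H-furo[3,4-c]furan-1-yl]-2-methoxyphenol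
Conditions: TBAF (2.5 equiv), AcOH (2.5 equiv), THF, 0 °C
Reagents that add atoms: none
Why: Fluoride cleavage of the two aryl silyl ethers; acetic acid buffers the phenoxides so that the para-hydroxybenzylic alcohol is not driven towards a quinone methide, and no other group reacts.

## Compound list

1 | allyloxy-tert-butyldimethylsilane | C=CCO[Si](C)(C)C(C)(C)C | starting material
2 | (E)-but-2-enal | C/C=C/C=O | starting material
3 | (E)-4-(tert-butyldimethylsilyloxy)but-2-enal | O=C/C=C/CO[Si](C)(C)C(C)(C)C | intermediate
4 | syringaldehyde | COc1cc(C=O)cc(OC)c1O | starting material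
5 | 4-(benzyloxy)-3,5-dimethoxybenzaldehyde | COc1cc(C=O)cc(OC)c1OCc1ccccc1 | intermediate
6 | (4S,5S)-5-[4-(benzyloxy)-3,5-dimethoxyphenyl]-4-{[(tert-butyldimethylsilyl)oxy]methyl}dihydrofuran-2(3H)-one | O=C1C[C@@H](CO[Si](C)(C)C(C)(C)C)[C@@H](c2cc(OC)c(OCc3ccccc3)c(OC)c2)O1 | intermediate
7 | vanillin | COc1cc(C=O)ccc1O | starting material
8 | 3-methoxy-4-(triisopropylsilyloxy)benzaldehyde | COc1cc(C=O)ccc1O[Si](C(C)C)(C(C)C)C(C)C | intermediate
9 | aldol adduct, 3,4-trans-4,5-cis lactone with C7 carbinol (both epimers) | O=C1[C@H](C(O)c2ccc(O[Si](C(C)C)(C(C)C)C(C)C)c(OC)c2)[C@@H](CO[Si](C)(C)C(C)(C)C)[C@@H](c2cc(OC)c(OCc3ccccc3)c(OC)c2)O1 | intermediate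
10 | C7 mesylate of 9 | O=C1[C@H](C(OS(C)(=O)=O)c2ccc(O[Si](C(C)C)(C(C)C)C(C)C)c(OC)c2)[C@@H](CO[Si](C)(C)C(C)(C)C)[C@@H](c2cc(OC)c(OCc3ccccc3)c(OC)c2)O1 | intermediate (not isolated)
11 | (3E,4S,5S)-arylidene lactone | O=C1/C(=C/c2ccc(O[Si](C(C)C)(C(C)C)C(C)C)c(OC)c2)[C@@H](CO[Si](C)(C)C(C)(C)C)[C@@H](c2cc(OC)c(OCc3ccccc3)c(OC)c2)O1 | intermediate
12 | (3S,4S,5S)-all-cis lactone | O=C1[C@@H](Cc2ccc(O[Si](C(C)C)(C(C)C)C(C)C)c(OC)c2)[C@@H](CO[Si](C)(C)C(C)(C)C)[C@@H](c2cc(OC)c(OCc3ccccc3)c(OC)c2)O1 | intermediate
13 | (1S,2S,3S)-butane-1,4-diol | OC[C@@H](Cc1ccc(O[Si](C(C)C)(C(C)C)C(C)C)c(OC)c1)[C@@H](CO[Si](C)(C)C(C)(C)C)[C@H](O)c1cc(OC)c(OCc2ccccc2)c(OC)c1 | intermediate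
14 | primary tosylate of 13 | Cc1ccc(S(=O)(=O)OC[C@@H](Cc2ccc(O[Si](C(C)C)(C(C)C)C(C)C)c(OC)c2)[C@@H](CO[Si](C)(C)C(C)(C)C)[C@H](O)c2cc(OC)c(OCc3ccccc3)c(OC)c2)cc1 | intermediate (not isolated)
15 | (2S,3S,4S)-all-cis tetrahydrofuran, bis-silyl ether | C1[C@@H](Cc2ccc(O[Si](C(C)C)(C(C)C)C(C)C)c(OC)c2)[C@@H](CO[Si](C)(C)C(C)(C)C)[C@@H](c2cc(OC)c(OCc3ccccc3)c(OC)c2)O1 | intermediate
16 | [(2S,3S,4S)-2-[4-(benzyloxy)-3,5-dimethoxyphenyl]-4-(4-hydroxy-3-methoxybenzyl)tetrahydrofuran-3-yl]methanol | C1[C@@H](Cc2ccc(O)c(OC)c2)[C@@H](CO)[C@@H](c2cc(OC)c(OCc3ccccc3)c(OC)c2)O1 | intermediate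
17 | para-quinone methide of 16 | C1[C@@H](C=C2C=CC(=O)C(OC)=C2)[C@@H](CO)[C@@H](c2cc(OC)c(OCc3ccccc3)c(OC)c2)O1 | intermediate (not isolated)
18 | (1R,3aS,4S,6aS)-furofuran, guaiacyl phenol free, central ring O-benzyl | COc1cc([C@@H]2OC[C@@H]3[C@H]2CO[C@@H]3c2cc(OC)c(OCc3ccccc3)c(OC)c2)ccc1O | intermediate
19 | triisopropylsilyl ether of 18 | COc1cc([C@@H]2OC[C@@H]3[C@H]2CO[C@@H]3c2cc(OC)c(OCc3ccccc3)c(OC)c2)ccc1O[Si](C(C)C)(C(C)C)C(C)C | intermediate
20 | furofuran with free central phenol | COc1cc([C@@H]2OC[C@@H]3[C@H]2CO[C@@H]3c2cc(OC)c(O)c(OC)c2)ccc1O[Si](C(C)C)(C(C)C)C(C)C | intermediate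
21 | (S)-4-benzyl-3-(chloroacetyl)oxazolidin-2-one | O=C(CCl)N1[C@@H](Cc2ccccc2)COC1=O | starting material
22 | aryloxyacetyl oxazolidinone | COc1cc([C@@H]2OC[C@@H]3[C@H]2CO[C@@H]3c2cc(OC)c(OCC(=O)N3[C@@H](Cc4ccccc4)COC3=O)c(OC)c2)ccc1O[Si](C(C)C)(C(C)C)C(C)C | intermediate
23 | 4-(tert-butyldimethylsilyloxy)-3,5-dimethoxybenzaldehyde | COc1cc(C=O)cc(OC)c1O[Si](C)(C)C(C)(C)C | intermediate
24 | (2S,3R)-syn aldol adduct | COc1cc([C@@H]2OC[C@@H]3[C@H]2CO[C@@H]3c2cc(OC)c(O[C@H](C(=O)N3[C@@H](Cc4ccccc4)COC3=O)[C@H](O)c3cc(OC)c(O[Si](C)(C)C(C)(C)C)c(OC)c3)c(OC)c2)ccc1O[Si](C(C)C)(C(C)C)C(C)C | intermediate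
25 | (1R,2R)-diol, bis-silyl ether | COc1cc([C@@H]2OC[C@@H]3[C@H]2CO[C@@H]3c2cc(OC)c(O[C@H](CO)[C@H](O)c3cc(OC)c(O[Si](C)(C)C(C)(C)C)c(OC)c3)c(OC)c2)ccc1O[Si](C(C)C)(C(C)C)C(C)C | intermediate
26 | CNP0317965.1 | COc1cc([C@@H]2OC[C@@H]3[C@H]2CO[C@@H]3c2cc(OC)c(O[C@H](CO)[C@H](O)c3cc(OC)c(O)c(OC)c3)c(OC)c2)ccc1O | target

## Step count and least certain steps

Total: 18 steps. Longest linear sequence: 15 steps (steps 1, 3, 5–14, 16–18, or equally steps 2, 3, 5–14, 16–18).

**Step 3 (key step).**
- Most likely failure: the homoenolate adds to a second molecule of enal and not to the electron-rich, weakly electrophilic aldehyde 5; or silanolate is lost from C9' of the homoenolate; or the cis and facial selectivities are too low with a β-alkyl enal.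
- Fallback, from 5 back to 6 by an auxiliary-controlled anti aldol. (S)-4-Benzyloxazolidin-2-one is N-acylated with pent-4-enoyl chloride (n-BuLi, THF, −78 °C) to give (S)-4-benzyl-3-(pent-4-enoyl)oxazolidin-2-one F1. The magnesium-catalysed anti aldol of F1 with 5 (MgCl2 (10 mol %), Et3N, Me3SiCl, EtOAc, rt) should give the silylated anti adduct F2, the chelated magnesium enolate being attacked on the face away from the benzyl group. In F2 the acyl carbon is C9', the α-carbon C8' and the carbinol carbon C7'; the anti relation of hydroxyl and allyl group is the one that maps onto the cis lactone. LiBH4 followed by acidic work-up removes the auxiliary and the trimethylsilyl group to give the (1S,2S)-diol F3. TBSCl and imidazole silylate the primary hydroxyl to give the silyl ether F4. OsO4 (cat.) with NaIO4 cleaves the terminal alkene, and the aldehyde closes onto the benzylic hydroxyl to give the lactol F5. Oxidation with [Pr4N][RuO4] (cat.) and N-methylmorpholine N-oxide then gives 6.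

**Step 11.**
- Most likely failure: further oxidation of 18, whose remaining benzylic C–H at C7 is flanked by an ether oxygen and a para-hydroxyphenyl ring, so that ring A is reopened at the ketone level.
- Fallback, from 16 back to 18 without relying on a clean stop. Oxidation is taken deliberately to the ketone with DDQ (2.2 equiv) in aqueous dioxane, which should give the hydroxy ketone F6. NaBH4 in MeOH at 0 °C, applied at once to limit enolisation at C8, gives the benzylic alcohol F7 as a mixture of C7 epimers. A catalytic amount of pyridinium para-toluenesulfonate in CH2Cl2 then dehydrates the para-hydroxybenzylic alcohol to quinone methide 17, which closes to 18 under thermodynamic control. The central ring is non-phenolic and should not ionise under these conditions.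

**Step 7.**
- Most likely failure: loss of the benzyl protecting group or hydrogenolysis of the benzylic lactone C–O bond alongside the alkene reduction, or a stalled reduction on the poisoned catalyst.
- Fallback, from 11 back to 12 by conjugate hydride addition in place of hydrogenation. LiBH(s-Bu)3 in THF at −78 °C reduces the arylidene lactone in the 1,4 sense, and the enolate is protonated kinetically at −78 °C with 2,6-di-tert-butyl-4-methylphenol. The proton is delivered to the face away from the C4 and C5 substituents, which gives the same all-cis lactone and touches no benzyl group.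

**Step 9.**
- Most likely failure: sulfonylation of the benzylic hydroxyl and ionisation at C7', which would scramble the concave aryl group; or migration of the silyl group from the C9' oxygen to a neighbouring hydroxyl before ring closure.
- Fallback, from 12 back to 15, replacing steps 8 and 9 by a lactol reduction. i-Bu2AlH in CH2Cl2 at −78 °C gives the lactol F8. Et3SiH with BF3·OEt2 in CH2Cl2 at −78 °C reduces the C9 oxocarbenium ion to the ether. No free diol is formed, and the low temperature is meant to keep the C7'–O bond from ionising.

## Further compounds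

F1 | step 3 | (S)-4-benzyl-3-(pent-4-enoyl)oxazolidin-2-one | C=CCCC(=O)N1[C@@H](Cc2ccccc2)COC1=O
F2 | step 3 | (4S)-4-benzyl-3-[(2R)-2-{(S)-[4-(benzyloxy)-3,5-dimethoxyphenyl](trimethylsilyloxy)methyl}pent-4-enoyl]oxazolidin-2-one | C=CC[C@@H](C(=O)N1[C@@H](Cc2ccccc2)COC1=O)[C@H](O[Si](C)(C)C)c1cc(OC)c(OCc2ccccc2)c(OC)c1
F3 | step 3 | (1S,2S)-1-[4-(benzyloxy)-3,5-dimethoxyphenyl]-2-(prop-2-en-1-yl)propane-1,3-diol | C=CC[C@@H](CO)[C@H](O)c1cc(OC)c(OCc2ccccc2)c(OC)c1
F4 | step 3 | (1S,2S)-1-[4-(benzyloxy)-3,5-dimethoxyphenyl]-2-{[(tert-butyldimethylsilyl)oxy]methyl}pent-4-en-1-ol | C=CC[C@@H](CO[Si](C)(C)C(C)(C)C)[C@H](O)c1cc(OC)c(OCc2ccccc2)c(OC)c1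
F5 | step 3 | (4S,5S)-5-[4-(benzyloxy)-3,5-dimethoxyphenyl]-4-{[(tert-butyldimethylsilyl)oxy]methyl}tetrahydrofuran-2-ol (both anomers) | OC1C[C@@H](CO[Si](C)(C)C(C)(C)C)[C@@H](c2cc(OC)c(OCc3ccccc3)c(OC)c2)O1
F6 | step 11 | [(3S,4S,5S)-5-[4-(benzyloxy)-3,5-dimethoxyphenyl]-4-(hydroxymethyl)tetrahydrofuran-3-yl](4-hydroxy-3-methoxyphenyl)methanone | C1[C@@H](C(=O)c2ccc(O)c(OC)c2)[C@@H](CO)[C@@H](c2cc(OC)c(OCc3ccccc3)c(OC)c2)O1
F7 | step 11 | C7 benzylic alcohol from F6 (both C7 epimers) | C1[C@@H](C(O)c2ccc(O)c(OC)c2)[C@@H](CO)[C@@H](c2cc(OC)c(OCc3ccccc3)c(OC)c2)O1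
F0 | step 7 | none | none
F8 | step 9 | lactol of 12 (both anomers) | OC1[C@@H](Cc2ccc(O[Si](C(C)C)(C(C)C)C(C)C)c(OC)c2)[C@@H](CO[Si](C)(C)C(C)(C)C)[C@@H](c2cc(OC)c(OCc3ccccc3)c(OC)c2)O1
A1 | alternative 1 | trans-disubstituted menthyloxy lactone with C7' dithiane and C7 carbinol | O=C1O[C@H](O[C@H]2C[C@@H](C)CC[C@@H]2C(C)C)[C@@H](C2(c3cc(OC)c(OCc4ccccc4)c(OC)c3)SCCCS2)[C@@H]1[C@@H](O)c1ccc(O[Si](C(C)C)(C(C)C)C(C)C)c(OC)c1
A2 | alternative 1 | (5S)-5-(menthyloxy)furan-2(5H)-one | O=C1C=C[C@@H](O[C@H]2C[C@@H](C)CC[C@@H]2C(C)C)O1
A3 | alternative 1 | 2-[4-(benzyloxy)-3,5-dimethoxyphenyl]-1,3-dithiane | COc1cc(C2SCCCS2)cc(OC)c1OCc1ccccc1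
A4 | alternative 2 | protected furofuran, guaiacyl O-triisopropylsilyl, central ring O-benzyl (same as 19) | COc1cc([C@@H]2OC[C@@H]3[C@H]2CO[C@@H]3c2cc(OC)c(OCc3ccccc3)c(OC)c2)ccc1O[Si](C(C)C)(C(C)C)C(C)C
A5 | alternative 2 | acyclic C7' methoxymethyl ether with (E)-styrene and C9' silyl ether | COCO[C@H](c1cc(OC)c(OCc2ccccc2)c(OC)c1)[C@H](CO[Si](C)(C)C(C)(C)C)/C=C/c1ccc(O[Si](C(C)C)(C(C)C)C(C)C)c(OC)c1
A6 | alternative 3 | bicyclic enol ether lactone with C7'=C8' double bond | COc1cc([C@@H]2OC(=O)C3=C(c4cc(OC)c(OCc5ccccc5)c(OC)c4)OC[C@@H]23)ccc1O[Si](C(C)C)(C(C)C)C(C)C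
A7 | alternative 3 | 1-aroyl-4-aryl-3-oxabicyclo[3.1.0]hexan-2-one (aroylcyclopropane lactone) | O=C1O[C@@H](c3ccc(O[Si](C(C)C)(C(C)C)C(C)C)c(OC)c3)[C@@H]2C[C@]12C(=O)c1cc(OC)c(OCc2ccccc2)c(OC)c1
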